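Two questions hung on the next run: how much target a flask rationed to 0.500 equiv of reagent gives, and when to stop it.

the same everywhere: substrate 0.10 M

| flask | reagent | remark | time |
|---|---|---|---|
| west | 0.70 equiv | run made earlier |  |
| north | 1.1 equiv | run made earlier |  |
| flask | 0.500 equiv |  | 25 min |

- west (time / min: target / %, substrate / %): 3.00: 23.7, 62.7; 6.00: 34.3, 46.6; 10.0: 36.7, 38.7; 15.0: 41.5, 30.6; 30.0: 39.7, 24.0
- north (time / min: target / %, substrate / %): 3.00: 36.5, 45.8; 6.00: 46.6, 28.7; 10.0: 54.6, 17.9; 15.0: 57.5, 10.9; 30.0: 61.4, 3.6

(readings scatter by 1 percentage point)

- in percentages every species weighs as the substrate in it: one side product counts as two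
- for target the crystals are counted in
- as a solid, counted per litre of solution: crystals
- on the list of suspects stand: substrate + reagent -> target; substrate + reagent -> isomer of the product; substrate + target -> side product; crystals <-> target

- time up to 25 min at which target stands highest
- the amount of target, in percent of the substrate charged, at that time

I scaled from the west run, which was charged at 0.70 equiv, so with less reagent than substrate, as the flask was to be. By its last reading it had used 76.0% of the substrate, more than its 0.70 equiv of reagent can account for, so substrate was going another way too. Its target read 41.5% at 15.0 min and 39.7% at 30.0 min, so it had stopped climbing. I divided the highest reading by the reagent charged: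

41.5% / 0.70 equiv = 0.593

This is the target per reagent: highest target as a fraction of the substrate charge, over reagent as a fraction of the same charge. Reagent is the limiting reagent in the flask, at 0.500 equiv, so I scaled by it:

0.593 × 0.500 equiv = 29.6%

I kept the charge and planned to stop near 15.0 min.

The forecast gave 30% (28% to 33%) at 12 min (9 min to 16 min), earlier than my stop, and held that “Crystals seem not to matter”.

The flask peaked at 27.3% at 12.5 min: the time lies inside the forecast's range, and the peak stands 0.70 percentage points below the low end of its range. Crystals held 2.04% of the substrate charge at that time, and how little target dissolves made no difference to the peak. Target per reagent in this flask came to 0.547, lower than the west reading.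

    substrate + reagent → target (k = 0.0380 /M/s)
    substrate + reagent → isomer of the product (k = 0.0140 /M/s)
    substrate + target → side product (k = 0.00640 /M/s)
    crystals ⇌ target, rate k4*(cs4 - [target]) while solid is left; crystals form when [target] > cs4 (solubility = 25.0 mM, k = 0.00870 /s)

For a neighbour charged with 0.300 equiv of reagent, the flask's figure gives 16.4%. The computed best there is 16.3%.

(The runs are calculated for an exercise; noise was put on by code.)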